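The runs stem from a simulated flask with made-up constants; scatter was added.

If a flask holds 1.1 µM of free enzyme against 11 mM of starting material, reckon in the fraction of the charge left.

| setting | amber | violet | delta | beta |
|---|---|---|---|---|
| starting material | 15 mM | 24 mM | 11 mM | 11 mM |
| gas | 1.8 mM (held) | 1.8 mM (held) | 1.8 mM (held) | 1.8 mM (held) |
| free enzyme | 1.1 µM | 1.1 µM | 1.1 µM | 1.1 µM |
| remark | run made earlier | run made earlier |  |  |
| time |  |  | 8.0 min | 20 min |

| run | time / min | target / % | second complex / % | starting material / % | first complex / % |
|---|---|---|---|---|---|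
| amber | 0.667 | 2.4 | 0.6 | 97.8 | 0.1 |
| amber | 2.00 | 5.7 | 0.2 | 95.9 | 0 |
| amber | 4.00 | 13.0 | 0 | 87.8 | 0 |
| amber | 6.00 | 19.0 | 0.5 | 84.5 | 0 |
| amber | 8.00 | 22.5 | 1.5 | 75.6 | 0.5 |
| violet | 0.667 | 0.5 | 1.1 | 99.2 | 1.5 |
| violet | 1.33 | 4.2 | 0 | 97.5 | 0.1 |
| violet | 2.50 | 5.6 | 1.5 | 92.3 | 0 |
| violet | 4.00 | 8.0 | 0.3 | 90.7 | 0 |
| violet | 8.00 | 18.2 | 0.4 | 82.7 | 0 |

(readings scatter by 1 percentage point)

- at the start none of the gas is in solution

- which of these there is most of at the end, counted by the starting material in it, delta (second complex / first complex / target / starting material)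
- which of these there is most of at the end, counted by the starting material in it, beta (second complex / first complex / target / starting material)
- the largest of these amounts at the end, in percent of the starting material charged, delta
- the largest of these amounts at the end, in percent of the starting material charged, beta

Define clearance as minus the natural log of the fraction left, divided by the time: a pseudo-first-order constant. Take the fraction left as one minus the last target reading. Amber gives 0.0319 min⁻¹; violet, with the same enzyme and a larger charge, gives less, 0.0251 min⁻¹. Draw the inverse of clearance as a straight line in the charge and read off the clearance at the charge of delta and beta, 0.0362 min⁻¹.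

Delta then keeps 74.9 % as starting material. Beta keeps 48.5 %, so target leads in beta at 51.5 %. The same line has clearance rising as starting material falls, so treat beta's remainder as high.

The forecast says starting material at 69 % for delta and target at 70 % for beta. Its ground: “The absolute rate therefore barely rises with starting material”.

The flasks give starting material at 71.0 % in delta and target at 63.6 % in beta.

    starting material + free enzyme ⇌ first complex (K = 51.0 M⁻¹, k = 50000 M⁻¹ s⁻¹)
    first complex → loaded enzyme + first product (k = 1900 min⁻¹)
    second substrate + loaded enzyme ⇌ second complex (K = 1200 M⁻¹, k = 4.10 × 10⁵ M⁻¹ s⁻¹)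
    second complex → free enzyme + target (k = 1400 min⁻¹)
    gas ⇌ second substrate, rate k5*(csat - [second substrate]) (kL = 8.10 min⁻¹)

Beta's remainder of 36 % gives a clearance of 0.0505 min⁻¹, above the 0.0362 min⁻¹ reckoned from the earlier runs. Now take the neighbouring flask: beta's recipe and 20 min, but 2.8 × 10⁻⁴ mM of free enzyme. Scale beta's own clearance, 0.0505 min⁻¹, by the enzyme ratio, 0.255, which gives 0.0128 min⁻¹ and a remainder of 77.3 %. That neighbouring flask holds 81.0 % starting material and 19.0 % target.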